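**Plan**
- Retrosynthesis: after removal of a MOM group from the 5-oxygen, the bonds O1–C8a and C4–C4a are cut together. This takes C4a/C8a out of the pyranone ring as an aryne and leaves O1–C2–C3–C4 closed on itself as the β-lactone (S)-14.
- Forward: ring A is delivered as the polarised aryne 15 (from silyl triflate 10). The pyranone ring then arises in one step from the four-membered lactone ring, by insertion of the two aryne carbons into its acyl C–O bond (4 → 6). MOM removal follows.
- Enabling feature: O1–C2–C3–C4 is a 3-hydroxy-acid unit, so O1 and C4 can be joined as an oxetan-2-one. The C5 oxygen sits next to C4a, so a 3-alkoxyaryne puts O1 on C8a and the acyl carbon on C4a, with no choice between two ring-A oxygens.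
- Stereochemistry: C2 is set as the (S)-carbinol by Noyori hydrogenation of β-keto ester 11. It is carried through lactonisation and ring expansion with its C–O bond intact.

Key step: step 9

Remark: the sense of step 6 is assigned by analogy with ethyl benzoylacetate, for which (R)-BINAP–Ru gives the (S)-alcohol; 1 and 11 are taken as purchasable.

**Route**

Step 1
Reactants: 1 2-hydroxy-3,4-dimethoxybenzaldehyde
Product: 2 2-(methoxymethoxy)-3,4-dimethoxybenzaldehyde
Conditions: MOMCl, i-Pr2NEt, CH2Cl2, 0 °C to rt
Reagents that add atoms: chloromethyl methyl ether, COCCl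
Why: O-alkylation of the phenol by the reactive α-chloro ether (MOM ether formation) should proceed even though the hydroxyl is hydrogen-bonded to the aldehyde.

Step 2
Reactants: 2 2-(methoxymethoxy)-3,4-dimethoxybenzaldehyde
Product: 4 2-(methoxymethoxy)-3,4-dimethoxyphenol, via aryl formate 3 (not isolated)
Conditions: mCPBA, CH2Cl2, 0 °C to rt; then K2CO3 (cat.), MeOH, rt
Reagents that add atoms: 3-chloroperbenzoic acid, O=C(OO)c1cccc(Cl)c1
Why: Baeyer–Villiger (Dakin-type) oxidation, in which the aryl group with ortho and para oxygen donors migrates to give the formate, which mild methanolysis cleaves without touching the MOM acetal.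

Step 3
Reactants: 4 2-(methoxymethoxy)-3,4-dimethoxyphenol
Product: 5 2-(methoxymethoxy)-3,4-dimethoxyphenyl N-isopropylcarbamate
Conditions: i-PrNCO, Et3N (cat.), CH2Cl2, rt
Reagents that add atoms: isopropyl isocyanate, CC(C)N=C=O
Why: Base-catalysed addition of the phenol to the isocyanate installs the carbamate that directs the next metalation.

Step 4
Reactants: 5 2-(methoxymethoxy)-3,4-dimethoxyphenyl N-isopropylcarbamate
Product: 8 2-(methoxymethoxy)-3,4-dimethoxy-6-(trimethylsilyl)phenyl N-isopropylcarbamate, via N-silyl carbamate 6 (not isolated), via N-silyl aryl silane 7 (not isolated)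
Conditions: TBSOTf, TMEDA, Et2O, 0 °C to rt; n-BuLi, TMEDA, −78 °C; TMSCl, −78 °C to rt; aq. citric acid work-up
Reagents that add atoms: chlorotrimethylsilane, C[Si](C)(C)Cl
Why: Directed ortho-metalation, in which the N-silylated O-carbamate directs lithiation to C6, the only position ortho to it, and the TMSCl quench at −78 °C should precede any anionic Fries shift.

Step 5
Reactants: 8 2-(methoxymethoxy)-3,4-dimethoxy-6-(trimethylsilyl)phenyl N-isopropylcarbamate
Product: 10 2-(methoxymethoxy)-3,4-dimethoxy-6-(trimethylsilyl)phenyl trifluoromethanesulfonate, via silyl phenol 9 (not isolated)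
Conditions: Et2NH, DBU, MeCN, 40 °C; then PhNTf2, rt
Reagents that add atoms: N-phenylbis(trifluoromethanesulfonimide), O=S(=O)(N(c1ccccc1)S(=O)(=O)C(F)(F)F)C(F)(F)F
Why: E1cB cleavage of the N–H carbamate by DBU (the isocyanate is trapped by Et2NH) frees the phenoxide, which is triflated in the same flask to the ortho-silylaryl triflate, the usual end of the carbamate route to aryne precursors.

Step 6
Reactants: 11 ethyl 3-(3,4-dimethoxyphenyl)-3-oxopropanoate
Product: 12 ethyl (S)-3-(3,4-dimethoxyphenyl)-3-hydroxypropanoate
Conditions: RuCl2[(R)-BINAP] (cat.), H2 (4–50 atm), EtOH, 50 °C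
Reagents that add atoms: none
Why: Noyori asymmetric hydrogenation of a β-keto ester, in which the ester-chelated Ru–BINAP hydride adds to one face of the ketone and so sets the (S)-carbinol centre, the later C2.

Step 7
Reactants: 12 ethyl (S)-3-(3,4-dimethoxyphenyl)-3-hydroxypropanoate
Product: 13 (S)-3-(3,4-dimethoxyphenyl)-3-hydroxypropanoic acid
Conditions: LiOH·H2O, THF/H2O, 0 °C; then 1 M HCl to pH 3, 0 °C
Reagents that add atoms: lithium hydroxide, [Li+].[OH-]
Why: Ester saponification, with a cold and only mildly acidic work-up so that the electron-rich benzylic alcohol is not dehydrated and the stereocentre is not touched.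

Step 8
Reactants: 13 (S)-3-(3,4-dimethoxyphenyl)-3-hydroxypropanoic acid
Product: 14 (S)-4-(3,4-dimethoxyphenyl)oxetan-2-one
Conditions: PhSO2Cl, pyridine, 0 °C; cold work-up, used at once
Reagents that add atoms: none
Why: β-Lactonisation by carboxyl activation (mixed sulfonic anhydride), in which the hydroxyl oxygen closes 4-exo-trig onto the activated acyl carbon, so the carbinol C–O bond and the (S) configuration are retained.

Step 9
Reactants: 14 (S)-4-(3,4-dimethoxyphenyl)oxetan-2-one, 10 2-(methoxymethoxy)-3,4-dimethoxy-6-(trimethylsilyl)phenyl trifluoromethanesulfonate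
Product: 17 (S)-2-(3,4-dimethoxyphenyl)-6,7-dimethoxy-5-(methoxymethoxy)chroman-4-one, via aryne 15 (not isolated), via alkoxide acyl fluoride 16 (not isolated)
Conditions: KF, 18-crown-6, THF, 0 °C to rt, 14 and 10 (1.5 equiv) added slowly
Reagents that add atoms: none
Why: Proposed new method: fluoride serves twice, it desilylates 10 to aryne 15 and it adds reversibly to the strained lactone carbonyl of 14 to give the ring-opened β-alkoxide acyl fluoride 16; the alkoxide then adds to 15 and the resulting aryl anion closes onto the acyl fluoride and expels fluoride, so the two aryne carbons are inserted into the acyl C–O bond and the four-membered ring becomes the six-membered pyranone ring. The closest known reaction types are the σ-insertion of arynes into the N–C(=O) bond of amides and cyclic ureas (ring expansion by two atoms) and into the acyl–O bond of carboxylic acids (ortho-hydroxyaryl ketones). The one ring closure is the 6-exo-trig attack of the aryl carbanion (C4a) on the acyl carbon (C4). No stereocentre is formed: C2 comes from 14 and keeps its configuration because its C–O and C–H bonds are not broken on the alkoxide pathway. The step needs regioselective addition to the unsymmetrical aryne, which the OMOM group beside the triple bond secures by sending the oxygen nucleophile to the remote aryne carbon (later C8a) and the carbanion to the adjacent one (later C4a, next to C5–O); it also needs the alkoxide to outrun the neutral carbonyl oxygen of 14, which its charge and an excess of soluble fluoride should secure.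

Step 10
Reactants: 17 (S)-2-(3,4-dimethoxyphenyl)-6,7-dimethoxy-5-(methoxymethoxy)chroman-4-one
Product: 18 (S)-2-(3,4-dimethoxyphenyl)-5-hydroxy-6,7-dimethoxychroman-4-one
Conditions: HCl (1 M in MeOH), 0 °C to rt
Reagents that add atoms: none
Why: Acid-catalysed acetal exchange removes the MOM group, which is peri to the carbonyl and should cleave at or below room temperature, where acid-induced opening of the ring at C2 is not expected.

**Compound list**
1 | 2-hydroxy-3,4-dimethoxybenzaldehyde | O=Cc1ccc(OC)c(OC)c1O | starting material
2 | 2-(methoxymethoxy)-3,4-dimethoxybenzaldehyde | O=Cc1ccc(OC)c(OC)c1OCOC | intermediate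
3 | 2-(methoxymethoxy)-3,4-dimethoxyphenyl formate | O=COc1ccc(OC)c(OC)c1OCOC | intermediate
4 | 2-(methoxymethoxy)-3,4-dimethoxyphenol | Oc1ccc(OC)c(OC)c1OCOC | intermediate
5 | 2-(methoxymethoxy)-3,4-dimethoxyphenyl N-isopropylcarbamate | CC(C)NC(=O)Oc1ccc(OC)c(OC)c1OCOC | intermediate
6 | 2-(methoxymethoxy)-3,4-dimethoxyphenyl N-(tert-butyldimethylsilyl)-N-isopropylcarbamate | CC(C)N(C(=O)Oc1ccc(OC)c(OC)c1OCOC)[Si](C)(C)C(C)(C)C | intermediate
7 | 2-(methoxymethoxy)-3,4-dimethoxy-6-(trimethylsilyl)phenyl N-(tert-butyldimethylsilyl)-N-isopropylcarbamate | CC(C)N(C(=O)Oc1c([Si](C)(C)C)cc(OC)c(OC)c1OCOC)[Si](C)(C)C(C)(C)C | intermediate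
8 | 2-(methoxymethoxy)-3,4-dimethoxy-6-(trimethylsilyl)phenyl N-isopropylcarbamate | CC(C)NC(=O)Oc1c([Si](C)(C)C)cc(OC)c(OC)c1OCOC | intermediate
9 | 2-(methoxymethoxy)-3,4-dimethoxy-6-(trimethylsilyl)phenol | Oc1c([Si](C)(C)C)cc(OC)c(OC)c1OCOC | intermediate
10 | 2-(methoxymethoxy)-3,4-dimethoxy-6-(trimethylsilyl)phenyl trifluoromethanesulfonate | COCOc1c(OC)c(OC)cc([Si](C)(C)C)c1OS(=O)(=O)C(F)(F)F | intermediate
11 | ethyl 3-(3,4-dimethoxyphenyl)-3-oxopropanoate | CCOC(=O)CC(=O)c1ccc(OC)c(OC)c1 | starting material
12 | ethyl (S)-3-(3,4-dimethoxyphenyl)-3-hydroxypropanoate | CCOC(=O)C[C@H](O)c1ccc(OC)c(OC)c1 | intermediate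
13 | (S)-3-(3,4-dimethoxyphenyl)-3-hydroxypropanoic acid | OC(=O)C[C@H](O)c1ccc(OC)c(OC)c1 | intermediate
14 | (S)-4-(3,4-dimethoxyphenyl)oxetan-2-one | O=C1C[C@@H](c2ccc(OC)c(OC)c2)O1 | intermediate
15 | 3-(methoxymethoxy)-4,5-dimethoxybenzyne | COCOC1=C(OC)C(OC)=CC#C1 | intermediate
16 | potassium (S)-1-(3,4-dimethoxyphenyl)-3-fluoro-3-oxopropan-1-olate | O=C(F)C[C@H]([O-])c1ccc(OC)c(OC)c1.[K+] | intermediate
17 | (S)-2-(3,4-dimethoxyphenyl)-6,7-dimethoxy-5-(methoxymethoxy)chroman-4-one | COCOc1c(OC)c(OC)cc2c1C(=O)C[C@@H](c1ccc(OC)c(OC)c1)O2 | intermediate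
18 | (S)-2-(3,4-dimethoxyphenyl)-5-hydroxy-6,7-dimethoxychroman-4-one | COc1ccc([C@@H]2CC(=O)c3c(cc(OC)c(OC)c3O)O2)cc1OC | target

**Count**
Total steps: 10. Longest linear sequence: 7 (steps 1–5, 9, 10).

**Steps most likely to fail**

Step 9 (proposed new method). The neutral carbonyl oxygen of the lactone may capture the aryne in place of the ring-opened alkoxide. The O-arylated lactonium ion would then ionise at the electron-rich benzylic carbon, so the ring could still form but with eroded enantiomeric purity. Fluoride-induced β-elimination of the lactone to the cinnamate, and chain growth of the alkoxide on further lactone, are two more drains. The fallback sets out from 14 and replaces the fluoride relay by a stable acyl acceptor made beforehand. Aminolysis of 14 (MeONHMe·HCl, Me2AlCl, CH2Cl2, 0 °C) gives (S)-3-(3,4-dimethoxyphenyl)-3-hydroxy-N-methoxy-N-methylpropanamide F1. This is deprotonated with KHMDS (THF, −78 °C) and treated with 10 and KF/18-crown-6. Addition of the alkoxide to aryne 15 and closure of the ortho carbanion onto the Weinreb amide should give 17 after work-up, where the route is rejoined. Both events, alkoxide addition to arynes and trapping of the ortho carbanion by an ester-level carbonyl, are established in aryne annulations of hydroxy esters, and the carbinol C–O bond is again untouched.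

Step 8. During or after ring closure the benzylic C–O bond may ionise, with loss of CO2 to the styrene, because the 3,4-dimethoxyphenyl group stabilises the cation. The fallback gives up the lactone and sets the stereocentre last; it sets out from 10. Compound 10 and commercial 3-(3,4-dimethoxyphenyl)propiolic acid (OC(=O)C#Cc1ccc(OC)c(OC)c1) with CsF in THF at 125 °C should undergo the known insertion of an aryne into the C–O bond of a carboxylic acid, followed by 6-endo oxa-Michael closure of the ortho-hydroxyaryl ynone. This gives 2-(3,4-dimethoxyphenyl)-6,7-dimethoxy-5-(methoxymethoxy)-4H-chromen-4-one F2, with the same aryne regiochemistry as in step 9. Asymmetric hydrogenation of the flavone with a chiral Ru–NHC catalyst should give (2S)-2-(3,4-dimethoxyphenyl)-6,7-dimethoxy-5-(methoxymethoxy)chroman-4-ol F3 (C4 epimers). Dess–Martin oxidation then returns the route to 17.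

Step 4. The carbamoyl group may migrate from oxygen to carbon (anionic Fries shift) before silylation, or lithiation next to the 4-methoxy group may compete. The fallback sets out from 4 and uses halogen in place of the directing group. Ortho-bromination (NBS, cat. i-Pr2NH, CH2Cl2, −78 to 0 °C) should give 6-bromo-2-(methoxymethoxy)-3,4-dimethoxyphenol F4, since C6 is ortho to the hydroxyl and para to a methoxy group. O-silylation (HMDS, 80 °C) gives [6-bromo-2-(methoxymethoxy)-3,4-dimethoxyphenoxy]trimethylsilane F5. Bromine–lithium exchange with n-BuLi (THF, −100 °C) triggers the O-to-C retro-Brook silyl shift, and Tf2O then gives 10, where the route is rejoined.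

**Further compounds**
F1 | step 9 | (S)-3-(3,4-dimethoxyphenyl)-3-hydroxy-N-methoxy-N-methylpropanamide | CON(C)C(=O)C[C@H](O)c1ccc(OC)c(OC)c1
F2 | step 8 | 2-(3,4-dimethoxyphenyl)-6,7-dimethoxy-5-(methoxymethoxy)-4H-chromen-4-one | COCOc1c(OC)c(OC)cc2oc(-c3ccc(OC)c(OC)c3)cc(=O)c12
F3 | step 8 | (2S)-2-(3,4-dimethoxyphenyl)-6,7-dimethoxy-5-(methoxymethoxy)chroman-4-ol | COCOc1c(OC)c(OC)cc2c1C(O)C[C@@H](c1ccc(OC)c(OC)c1)O2
F4 | step 4 | 6-bromo-2-(methoxymethoxy)-3,4-dimethoxyphenol | Oc1c(Br)cc(OC)c(OC)c1OCOC
F5 | step 4 | [6-bromo-2-(methoxymethoxy)-3,4-dimethoxyphenoxy]trimethylsilane | C[Si](C)(C)Oc1c(Br)cc(OC)c(OC)c1OCOC
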